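**Retrosynthetic overview**
1. Target 24 ⇐ one-pot syn-hydroxy-acyloxylation of the C8=C9 alkene of dienone 22 (forms C8–O and C9–O, sets C8 and C9 anti to the C7 angelate).
2. 22 ⇐ ring-closing metathesis (seven-membered ring, last ring formed) of a 1,3-cis-dialkenyl cyclobutane; C7–O centre from a catalyst-controlled vinyl addition, then angeloylation; enone from DDQ oxidation of the C1 silyl ether.
3. C5–C6(Me)2–CHO arm ⇐ HWE olefination of the cyclobutanone, conjugate reduction, double methylation, nitrile half-reduction.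
4. Cyclobutane and six-membered ring (formed together, first) ⇐ intramolecular vinylketene–alkene [2+2] of acid 7; the C1 silyloxy centre relays absolute configuration.
5. Acid 7 ⇐ asymmetric vinylogous Mukaiyama aldol of dienal 3 with silyl dienolate 5.

Assumption: longipinane locants are used for all intermediates (C1 = ketone carbon, C2=C3(Me), cyclobutane = C4–C5–C11–C10, C6 = CMe2, C7–C9 = oxygenated carbons); "upper face" is the cyclobutane face carrying the C1–C3 bridge; angelic anhydride, (+)-MIB and the disulfonimide catalyst are taken as purchasable.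

**Step 1**
Reactants: 1 (2E)-3-methylpent-2-en-4-yn-1-ol
Product: 2 (2E)-3-methylpenta-2,4-dien-1-ol
Conditions: H2 (1 atm), Pd/CaCO3–Pb(OAc)2 (Lindlar catalyst), quinoline, pentane–Et2O, 0 °C
Reagents that add atoms: none
Why: Lindlar semi-hydrogenation reduces only the terminal alkyne and leaves the (E)-trisubstituted alkene untouched.

**Step 2**
Reactants: 2 (2E)-3-methylpenta-2,4-dien-1-ol
Product: 3 (2E)-3-methylpenta-2,4-dienal
Conditions: MnO2 (15 equiv), CH2Cl2, rt
Reagents that add atoms: none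
Why: MnO2 oxidation of the allylic alcohol gives the dienal with retention of alkene geometry.

**Step 3**
Reactants: 4 methyl 3-methylbut-2-enoate
Product: 5 (1Z)-1-methoxy-3-methyl-1-(tert-butyldimethylsilyloxy)buta-1,3-diene
Conditions: LiN(iPr)2, THF, −78 °C; TBSCl, DMPU, −78 °C → rt; distil
Reagents that add atoms: tert-butyldimethylsilyl chloride, CC(C)(C)[Si](C)(C)Cl
Why: γ-deprotonation of the senecioate and O-silylation of the dienolate (silyl ketene acetal formation).

**Step 4**
Reactants: 3 (2E)-3-methylpenta-2,4-dienal; 5 (1Z)-1-methoxy-3-methyl-1-(tert-butyldimethylsilyloxy)buta-1,3-diene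
Product: 6 methyl (2E,5S,6E)-5-(tert-butyldimethylsilyloxy)-3,7-dimethylnona-2,6,8-trienoate
Conditions: (S)-3,3′-bis[3,5-bis(trifluoromethyl)phenyl]-1,1′-binaphthyl-2,2′-disulfonimide (2 mol %), Et2O, −78 °C
Reagents that add atoms: none
Why: catalytic asymmetric vinylogous Mukaiyama aldol reaction with silyl transfer; the catalyst antipode is chosen to direct the γ-carbon of 5 to the Si face of the aldehyde, setting the silyloxy carbon (later C1) as S, and the s-trans dienolate gives the (2E)-enoate.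

**Step 5**
Reactants: 6 methyl (2E,5S,6E)-5-(tert-butyldimethylsilyloxy)-3,7-dimethylnona-2,6,8-trienoate
Product: 7 (2E,5S,6E)-5-(tert-butyldimethylsilyloxy)-3,7-dimethylnona-2,6,8-trienoic acid
Conditions: LiOH·H2O, THF–MeOH–H2O, rt; AcOH to pH 5
Reagents that add atoms: lithium hydroxide, [Li+].[OH-]
Why: saponification; the silyl ether and both alkene geometries are stable to mild base.

**Step 6**
Reactants: 7 (2E,5S,6E)-5-(tert-butyldimethylsilyloxy)-3,7-dimethylnona-2,6,8-trienoic acid
Product: 10 exo-methylene cyclobutanone 4-(tert-butyldimethylsilyloxy)-7-methyl-2-methylidene-7-vinylbicyclo[3.1.1]heptan-6-one, via acid chloride 8 (not isolated), via vinylketene 9 (not isolated)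
Conditions: 1-chloro-N,N,2-trimethylprop-1-en-1-amine, CH2Cl2, 0 °C; then slow addition to Et3N, toluene, 110 °C (5 mM)
Reagents that add atoms: none
Why: 1,4-dehydrochlorination gives vinylketene 9, and its intramolecular ketene–alkene [2+2] cycloaddition (bridged mode) joins the ketene carbonyl carbon (C5) to C11 and the α-carbon (C4) to C10; suprafacial addition to the (E)-alkene puts the C10 methyl on the upper face and the vinyl on the lower face, and allylic 1,3-strain at the silyloxy carbon (its H eclipsing the alkene) fixes the alkene face, so C4, C10 and C11 follow from C1.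

**Step 7**
Reactants: 10 exo-methylene cyclobutanone
Product: 11 4-(tert-butyldimethylsilyloxy)-2,7-dimethyl-7-vinylbicyclo[3.1.1]hept-2-en-6-one
Conditions: RhCl3·3H2O (5 mol %), EtOH, 70 °C
Reagents that add atoms: none
Why: rhodium hydride alkene isomerisation (β-pinene to α-pinene type) moves the exocyclic methylene to the only non-bridgehead ring position, C2=C3; this flattens the three-carbon bridge and opens the upper face of C5 for step 9.

**Step 8**
Reactants: 11 endo-alkene cyclobutanone; 12 diethyl (cyanomethyl)phosphonate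
Product: 13 2-[4-(tert-butyldimethylsilyloxy)-2,7-dimethyl-7-vinylbicyclo[3.1.1]hept-2-en-6-ylidene]acetonitrile (E/Z mixture)
Conditions: NaH, THF, 0 → 65 °C
Reagents that add atoms: none
Why: Horner–Wadsworth–Emmons olefination of the strained, non-enolisable cyclobutanone; the alkene geometry is irrelevant.

**Step 9**
Reactants: 13 alkylidene acetonitrile
Product: 14 2-[4-(tert-butyldimethylsilyloxy)-2,7-dimethyl-7-vinylbicyclo[3.1.1]hept-2-en-6-yl]acetonitrile (C5–H on the upper face, CH2CN on the face of the vinyl group)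
Conditions: Mg, MeOH, 0 °C → rt
Reagents that add atoms: none
Why: dissolving-metal conjugate reduction of the unsaturated nitrile; C5 is protonated from the face of the flat C1–C3 bridge because the C10 vinyl group blocks the other face (as in hydride additions to chrysanthenone), which sets C5.

**Step 10**
Reactants: 14 nitrile
Product: 16 2-methyl-2-[4-(tert-butyldimethylsilyloxy)-2,7-dimethyl-7-vinylbicyclo[3.1.1]hept-2-en-6-yl]propanenitrile, via monomethyl nitrile 15 (not isolated)
Conditions: LiN(iPr)2, THF–DMPU, −78 °C, MeI; then LiN(iPr)2, MeI in the same flask, −78 → 0 °C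
Reagents that add atoms: iodomethane, CI
Why: two successive nitrile-anion alkylations build the C6 gem-dimethyl quaternary carbon.

**Step 11**
Reactants: 16 gem-dimethyl nitrile
Product: 18 2-methyl-2-[4-(tert-butyldimethylsilyloxy)-2,7-dimethyl-7-vinylbicyclo[3.1.1]hept-2-en-6-yl]propanal, via N-aluminio aldimine 17 (not isolated)
Conditions: iBu2AlH, toluene, −78 °C; aqueous Rochelle salt
Reagents that add atoms: water, O
Why: DIBAL half-reduction of the hindered nitrile stops at the aldimine, which is hydrolysed on work-up to the C7 aldehyde.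

**Step 12**
Reactants: 18 aldehyde
Product: 19 (3R)-4-methyl-4-[4-(tert-butyldimethylsilyloxy)-2,7-dimethyl-7-vinylbicyclo[3.1.1]hept-2-en-6-yl]pent-1-en-3-ol
Conditions: (CH2=CH)2Zn [from CH2=CHMgBr, ZnCl2, dioxane], (+)-MIB [(2R)-3-exo-morpholinoisoborneol] (10 mol %), toluene, −20 → 0 °C; H2O
Reagents that add atoms: vinylmagnesium bromide, C=C[Mg]Br
Why: amino-alcohol-catalysed enantioselective organozinc addition; the (+)-MIB–zinc complex delivers vinyl to the Re face of the aldehyde under reagent control (the remote skeleton offers no bias), setting C7.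

**Step 13**
Reactants: 19 allylic alcohol
Product: 20 angelate [(Z)-2-methylbut-2-enoate] of 19
Conditions: LiN(SiMe3)2, THF, −40 °C; angelic anhydride, −40 → 0 °C
Reagents that add atoms: angelic anhydride, C/C=C(/C)C(=O)OC(=O)/C(C)=C\C
Why: acylation of the lithium alkoxide at low temperature without a nucleophilic amine catalyst keeps the (Z) geometry of the angelate.

**Step 14**
Reactants: 20 angelate diene
Product: 21 7-angeloyloxy-1-(tert-butyldimethylsilyloxy)longipina-2,8-diene
Conditions: second-generation Hoveyda–Grubbs catalyst [RuCl2(H2IMes)(=CH-C6H4-2-OiPr)] (10 mol %), 1,4-benzoquinone (20 mol %), toluene (2 mM), 80 °C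
Reagents that add atoms: none
Why: ring-closing olefin metathesis; the two vinyl groups sit 1,3-cis on the lower face of the cyclobutane and the gem-dimethyl group pre-organises them, closing the seven-membered ring with the C8=C9 alkene.

**Step 15**
Reactants: 21 tricyclic silyl ether
Product: 22 7-angeloyloxylongipina-2,8-dien-1-one
Conditions: DDQ (1.5 equiv), CH2Cl2–pH 7 buffer (20:1), rt
Reagents that add atoms: none
Why: DDQ oxidation of an allylic silyl ether: hydride abstraction from the allylic C1–H and loss of the silyl group give the conjugated enone directly.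

**Step 16**
Reactants: 22 dienone
Product: 24 (4R,5S,7S,8S,9S,10R,11R)-7-angeloyloxy-9-hydroxy-8-(3-methylbutanoyloxy)longipin-2-en-1-one (CNP0128158.1), via 8,9-diol 23 (not isolated)
Conditions: OsO4 (2 mol %), NMO·H2O (1.1 equiv), Ph2BOCH2CH2NH2 (10 mol %), CH2Cl2–MeCN, 0 °C → rt; then iPr2NEt, Me2CHCH2COCl, 0 °C
Reagents that add atoms: N-methylmorpholine N-oxide, C[N+]1([O-])CCOCC1; water, O; 3-methylbutanoyl chloride, CC(C)CC(Cl)=O
Why: Proposed new method: tandem osmium/borinic-acid-catalysed syn-hydroxyacyloxylation of an alkene. OsO4 adds [3+2] to the only electron-rich alkene (C8=C9) on the face anti to the allylic C7 angelate (Kishi's rule). The diphenylborinic acid catalyst cleaves the hindered osmate ester (as arylboronic acids do in boronate-trapped dihydroxylations) and holds the cis-diol as a tetracoordinate borinate. The acid chloride then acylates the less hindered O8 (O9 is neopentylic, next to quaternary C10), which sets C8 and C9 and forms both C–O bonds in one operation. The closest known reactions are the Upjohn/Narasaka dihydroxylation and the borinic-acid-catalysed regioselective monoacylation of cis-1,2-diols, which have not been merged.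

**Compound list**
1 | (2E)-3-methylpent-2-en-4-yn-1-ol | C#C/C(C)=C/CO | starting material
2 | (2E)-3-methylpenta-2,4-dien-1-ol | C=C/C(C)=C/CO | intermediate
3 | (2E)-3-methylpenta-2,4-dienal | C=C/C(C)=C/C=O | intermediate
4 | methyl 3-methylbut-2-enoate | COC(=O)C=C(C)C | starting material
5 | (1Z)-1-methoxy-3-methyl-1-(tert-butyldimethylsilyloxy)buta-1,3-diene | C=C(C)/C=C(/OC)O[Si](C)(C)C(C)(C)C | intermediate
6 | methyl (2E,5S,6E)-5-(tert-butyldimethylsilyloxy)-3,7-dimethylnona-2,6,8-trienoate | COC(=O)/C=C(\C)C[C@H](O[Si](C)(C)C(C)(C)C)/C=C(\C)C=C | intermediate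
7 | (2E,5S,6E)-5-(tert-butyldimethylsilyloxy)-3,7-dimethylnona-2,6,8-trienoic acid | OC(=O)/C=C(\C)C[C@H](O[Si](C)(C)C(C)(C)C)/C=C(\C)C=C | intermediate
8 | acid chloride of 7 (not isolated) | ClC(=O)/C=C(\C)C[C@H](O[Si](C)(C)C(C)(C)C)/C=C(\C)C=C | intermediate
9 | vinylketene (5S,6E)-5-(tert-butyldimethylsilyloxy)-7-methyl-3-methylidenenona-1,6,8-trien-1-one (not isolated) | O=C=CC(=C)C[C@H](O[Si](C)(C)C(C)(C)C)/C=C(\C)C=C | intermediate
10 | 4-(tert-butyldimethylsilyloxy)-7-methyl-2-methylidene-7-vinylbicyclo[3.1.1]heptan-6-one; C5 ketone, C10 methyl on the upper face and vinyl on the lower face, C1 silyloxy group on the side of the ketone bridge | O=C1[C@H]2[C@@H](O[Si](C)(C)C(C)(C)C)CC(=C)[C@@H]1[C@@]2(C)C=C | intermediate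
11 | 4-(tert-butyldimethylsilyloxy)-2,7-dimethyl-7-vinylbicyclo[3.1.1]hept-2-en-6-one (C2=C3 isomer of 10) | O=C1[C@H]2[C@@H](O[Si](C)(C)C(C)(C)C)C=C(C)[C@@H]1[C@@]2(C)C=C | intermediate
12 | diethyl (cyanomethyl)phosphonate | CCOP(=O)(CC#N)OCC | starting material
13 | 2-[4-(tert-butyldimethylsilyloxy)-2,7-dimethyl-7-vinylbicyclo[3.1.1]hept-2-en-6-ylidene]acetonitrile (E/Z mixture) | N#CC=C1[C@H]2[C@@H](O[Si](C)(C)C(C)(C)C)C=C(C)[C@@H]1[C@@]2(C)C=C | intermediate
14 | 2-[4-(tert-butyldimethylsilyloxy)-2,7-dimethyl-7-vinylbicyclo[3.1.1]hept-2-en-6-yl]acetonitrile (C5–H on the upper face) | N#CC[C@@H]1[C@H]2[C@@H](O[Si](C)(C)C(C)(C)C)C=C(C)[C@@H]1[C@@]2(C)C=C | intermediate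
15 | monomethylated nitrile (epimers at the nitrile carbon; not isolated) | N#CC(C)[C@@H]1[C@H]2[C@@H](O[Si](C)(C)C(C)(C)C)C=C(C)[C@@H]1[C@@]2(C)C=C | intermediate
16 | 2-methyl-2-[4-(tert-butyldimethylsilyloxy)-2,7-dimethyl-7-vinylbicyclo[3.1.1]hept-2-en-6-yl]propanenitrile | N#CC(C)(C)[C@@H]1[C@H]2[C@@H](O[Si](C)(C)C(C)(C)C)C=C(C)[C@@H]1[C@@]2(C)C=C | intermediate
17 | N-(diisobutylaluminio) aldimine of 18 (not isolated) | CC(C)C[Al](CC(C)C)N=CC(C)(C)[C@@H]1[C@H]2[C@@H](O[Si](C)(C)C(C)(C)C)C=C(C)[C@@H]1[C@@]2(C)C=C | intermediate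
18 | 2-methyl-2-[4-(tert-butyldimethylsilyloxy)-2,7-dimethyl-7-vinylbicyclo[3.1.1]hept-2-en-6-yl]propanal | O=CC(C)(C)[C@@H]1[C@H]2[C@@H](O[Si](C)(C)C(C)(C)C)C=C(C)[C@@H]1[C@@]2(C)C=C | intermediate
19 | (3R)-4-methyl-4-[4-(tert-butyldimethylsilyloxy)-2,7-dimethyl-7-vinylbicyclo[3.1.1]hept-2-en-6-yl]pent-1-en-3-ol | O[C@H](C=C)C(C)(C)[C@@H]1[C@H]2[C@@H](O[Si](C)(C)C(C)(C)C)C=C(C)[C@@H]1[C@@]2(C)C=C | intermediate
20 | angelate [(Z)-2-methylbut-2-enoate] of 19 | C/C=C(/C)C(=O)O[C@H](C=C)C(C)(C)[C@@H]1[C@H]2[C@@H](O[Si](C)(C)C(C)(C)C)C=C(C)[C@@H]1[C@@]2(C)C=C | intermediate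
21 | 7-angeloyloxy-1-(tert-butyldimethylsilyloxy)longipina-2,8-diene | C/C=C(/C)C(=O)O[C@@H]1C=C[C@@]2(C)[C@@H]3[C@@H](O[Si](C)(C)C(C)(C)C)C=C(C)[C@H]2[C@@H]3C1(C)C | intermediate
22 | 7-angeloyloxylongipina-2,8-dien-1-one | C/C=C(/C)C(=O)O[C@@H]1C=C[C@@]2(C)[C@@H]3C(=O)C=C(C)[C@H]2[C@@H]3C1(C)C | intermediate
23 | 7-angeloyloxy-8,9-dihydroxylongipin-2-en-1-one (8-OH and 9-OH cis to each other and anti to the 7-ester; not isolated) | C/C=C(/C)C(=O)O[C@@H]1[C@@H](O)[C@@H](O)[C@@]2(C)[C@@H]3C(=O)C=C(C)[C@H]2[C@@H]3C1(C)C | intermediate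
24 | (4R,5S,7S,8S,9S,10R,11R)-7-angeloyloxy-9-hydroxy-8-(3-methylbutanoyloxy)longipin-2-en-1-one | C/C=C(/C)C(=O)O[C@@H]1[C@@H](OC(=O)CC(C)C)[C@@H](O)[C@@]2(C)[C@@H]3C(=O)C=C(C)[C@H]2[C@@H]3C1(C)C | target

**Totals and risks**
Total step count: 16. Longest linear sequence: 15 steps (1 → 24 through steps 1, 2 and 4–16; step 3 is the side branch from 4).

Steps most likely to fail:

Step 16 (the new reaction). Risks are incomplete O8/O9 regiocontrol, acyl migration, or competing oxidation of the angelate alkene. The fallback uses known chemistry, stepwise and with tin in place of boron. It sets out from 22: Upjohn dihydroxylation (OsO4 cat., NMO, acetone–H2O) gives diol 23, which is isolated. Bu2SnO in toluene at 80 °C converts it into the dibutylstannylene acetal F11, and 3-methylbutanoyl chloride at 0 °C acylates the less hindered tin-bound O8. The fallback returns to the route at 24.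

Step 9 (facial selectivity at C5). Both faces of C5 are crowded, so protonation may occur mainly on the lower face and give the useless C5 epimer. The fallback turns that same bias to advantage and fixes C5 only after ring closure. It sets out from ketone 11: 2-lithio-2-methylpropanenitrile (isobutyronitrile, LiN(iPr)2, THF, −78 °C) adds from the lower face to give the β-hydroxy nitrile F1. iBu2AlH gives the β-hydroxy aldehyde F2. Divinylzinc/(+)-MIB gives the diol F3. LiN(SiMe3)2/angelic anhydride acylates only the secondary hydroxyl to give the hydroxy angelate F4. Ring-closing metathesis with the second-generation Hoveyda–Grubbs catalyst gives the tricyclic tertiary alcohol F5. Methyl chlorooxoacetate/DMAP gives the methyl oxalate F6. Barton-type radical deoxygenation ((Me3Si)3SiH, AIBN, toluene, 80 °C) then delivers hydrogen to the only open lobe of the ring-locked C5 radical. The fallback returns to the route at 21.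

Step 12 (asymmetric vinyl transfer to a neopentyl aldehyde). The addition may be slow or poorly selective. The fallback replaces it with a reagent-controlled ketone reduction. It sets out from 18: CH2=CHMgBr (THF, −78 °C) gives the C7-epimeric allylic alcohols F7. Dess–Martin periodinane gives the vinyl ketone F8. Ring-closing metathesis (second-generation Hoveyda–Grubbs catalyst, toluene, 80 °C) gives the cycloheptenone F9. (S)-Me-CBS oxazaborolidine/catecholborane reduction (tert-alkyl side as the large group) gives the (7R)-allylic alcohol F10. LiN(SiMe3)2/angelic anhydride then returns to the route at 21.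

**Further compounds**
F1 | step 9 | 2-[6-hydroxy-4-(tert-butyldimethylsilyloxy)-2,7-dimethyl-7-vinylbicyclo[3.1.1]hept-2-en-6-yl]-2-methylpropanenitrile (C5–OH on the upper face) | N#CC(C)(C)[C@]1(O)[C@H]2[C@@H](O[Si](C)(C)C(C)(C)C)C=C(C)[C@@H]1[C@@]2(C)C=C
F2 | step 9 | β-hydroxy aldehyde corresponding to F1 | O=CC(C)(C)[C@]1(O)[C@H]2[C@@H](O[Si](C)(C)C(C)(C)C)C=C(C)[C@@H]1[C@@]2(C)C=C
F3 | step 9 | (3R)-vinyl carbinol diol from F2 | O[C@H](C=C)C(C)(C)[C@]1(O)[C@H]2[C@@H](O[Si](C)(C)C(C)(C)C)C=C(C)[C@@H]1[C@@]2(C)C=C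
F4 | step 9 | 7-O-angelate of F3 (tertiary OH free) | C/C=C(/C)C(=O)O[C@H](C=C)C(C)(C)[C@]1(O)[C@H]2[C@@H](O[Si](C)(C)C(C)(C)C)C=C(C)[C@@H]1[C@@]2(C)C=C
F5 | step 9 | 7-angeloyloxy-5-hydroxy-1-(tert-butyldimethylsilyloxy)longipina-2,8-diene | C/C=C(/C)C(=O)O[C@@H]1C=C[C@@]2(C)[C@@H]3[C@@H](O[Si](C)(C)C(C)(C)C)C=C(C)[C@H]2[C@]3(O)C1(C)C
F6 | step 9 | methyl oxalate of F5 | C/C=C(/C)C(=O)O[C@@H]1C=C[C@@]2(C)[C@@H]3[C@@H](O[Si](C)(C)C(C)(C)C)C=C(C)[C@H]2[C@]3(OC(=O)C(=O)OC)C1(C)C
F7 | step 12 | C7-epimeric mixture of vinyl carbinols (19 and its C7 epimer) | OC(C=C)C(C)(C)[C@@H]1[C@H]2[C@@H](O[Si](C)(C)C(C)(C)C)C=C(C)[C@@H]1[C@@]2(C)C=C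
F8 | step 12 | 4-methyl-4-[4-(tert-butyldimethylsilyloxy)-2,7-dimethyl-7-vinylbicyclo[3.1.1]hept-2-en-6-yl]pent-1-en-3-one | C=CC(=O)C(C)(C)[C@@H]1[C@H]2[C@@H](O[Si](C)(C)C(C)(C)C)C=C(C)[C@@H]1[C@@]2(C)C=C
F9 | step 12 | 1-(tert-butyldimethylsilyloxy)longipina-2,8-dien-7-one | O=C1C=C[C@@]2(C)[C@@H]3[C@@H](O[Si](C)(C)C(C)(C)C)C=C(C)[C@H]2[C@@H]3C1(C)C
F10 | step 12 | (7R)-1-(tert-butyldimethylsilyloxy)longipina-2,8-dien-7-ol | O[C@@H]1C=C[C@@]2(C)[C@@H]3[C@@H](O[Si](C)(C)C(C)(C)C)C=C(C)[C@H]2[C@@H]3C1(C)C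
F11 | step 16 | 8,9-O-dibutylstannylene acetal of diol 23 | C/C=C(/C)C(=O)O[C@@H]1[C@H]2O[Sn](CCCC)(CCCC)O[C@H]2[C@@]4(C)[C@@H]5C(=O)C=C(C)[C@H]4[C@@H]5C1(C)C
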